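**Plan**

- Cuts: the sulfate O–S and acetate O–C bonds come off first, then the benzoate C(=O)O–CH bond between the two halves. In ring A the aryl–CH2 bond at C6 and the aryl–carboxyl bond at C1 are cut together; in ring B the aryl–CH2 bond is cut; in each side chain the bond between the epoxide-derived CH2 next to the carbinol and the following carbon is cut.
- Enabling feature: in ring A the carboxyl-bearing C1 lies between the oxygen-bearing C2 and the chain-bearing C6. Chain, carboxyl and oxygen on three consecutive ring carbons is the pattern left when a 3-alkoxybenzyne takes up a carbon nucleophile away from oxygen and CO2 next to it.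
- Forward order: both benzene rings are bought and no ring is formed. Each C11 chain comes from a 2-propyloxirane and a C6 Grignard reagent. The ring A chain goes on together with the carboxyl group through the aryne, the ring B chain by B-alkyl Suzuki coupling. The halves are joined by Mitsunobu esterification, then acetate, sulfate and debenzylation follow.
- Stereochemistry: both carbinol centres come from enantiopure 2-propyloxirane. The acetoxy centre (S) is carried unchanged from the (S)-epoxide; the ester centre (S) arises from the (R)-epoxide by Mitsunobu inversion.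

Key step: step 6

Remark: both enantiomers of 2-propyloxirane are taken as commercial (each is also accessible by hydrolytic kinetic resolution of the racemate).
Remark: the Grignard partner of the key step is prepared as its chloride, the halide on magnesium being a spectator; this shortens its preparation to three steps.
Remark: the sulfate half-ester in 27 and 28 is written as the neutral hydrogen sulfate of the target SMILES; in practice it would be handled as its sodium salt and the free acid liberated only at the end by brief cation exchange (H+ resin, 0 °C).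

**Route**

Step 1
Reactants: 1 1-fluoro-3,5-dimethoxybenzene
Product: 2 5-fluorobenzene-1,3-diol
Conditions: BBr3, CH2Cl2, −78 °C to rt; H2O
Reagents that add atoms: none
Why: BBr3-mediated cleavage of aryl methyl ethers is routine for resorcinol dimethyl ethers and leaves the aryl fluoride untouched.

Step 2
Reactants: 2 5-fluorobenzene-1,3-diol
Product: 3 1,3-bis(benzyloxy)-5-fluorobenzene
Conditions: BnBr, K2CO3, DMF, 50 °C
Reagents that add atoms: benzyl bromide, BrCc1ccccc1
Why: Williamson etherification of both phenoxides with a reactive benzylic halide should proceed cleanly, the unactivated C–F bond being inert to substitution under these conditions.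

Step 3
Reactants: 4 1-bromo-6-chlorohexane; 5 (S)-2-propyloxirane
Product: 7 (S)-11-chloroundecan-4-ol, via 6-chlorohexylmagnesium bromide 6 (not isolated)
Conditions: Mg, THF, 25 °C; then CuI (10 mol %), 5, THF, −30 to 0 °C; aq. NH4Cl
Reagents that add atoms: none
Why: Magnesium inserts selectively into the C–Br bond, and the copper-catalysed Grignard opening of the terminal epoxide occurs by SN2 attack at the unsubstituted carbon, so the (S) centre of 5 is carried over unchanged.

Step 4
Reactants: 7 (S)-11-chloroundecan-4-ol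
Product: 8 (S)-tert-butyl[(11-chloroundecan-4-yl)oxy]dimethylsilane
Conditions: TBSCl, imidazole, DMF, rt
Reagents that add atoms: tert-butyldimethylsilyl chloride, CC(C)(C)[Si](C)(C)Cl
Why: Standard imidazole-promoted silylation of a secondary alcohol gives an ether that withstands Grignard formation and the aryne step.

Step 5
Reactants: 8 (S)-tert-butyl[(11-chloroundecan-4-yl)oxy]dimethylsilane
Product: 9 (S)-{8-[(tert-butyldimethylsilyl)oxy]undecyl}magnesium chloride (titrated THF solution, used directly)
Conditions: Mg turnings (I2-activated), THF, 60 °C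
Reagents that add atoms: magnesium, [Mg]
Why: Grignard formation by insertion of magnesium into a primary C–Cl bond is reliable in warm THF, gives little Wurtz coupling and does not affect the remote silyl ether or its stereocentre.

Step 6
Reactants: 3 1,3-bis(benzyloxy)-5-fluorobenzene; 9 (S)-{8-[(tert-butyldimethylsilyl)oxy]undecyl}magnesium chloride
Product: 13 2,4-bis(benzyloxy)-6-[(S)-8-(tert-butyldimethylsilyloxy)undecyl]benzoic acid, via aryllithium 10 (not isolated), via aryne 11 (not isolated), via arylmagnesium chloride 12 (not isolated)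
Conditions: 3, sec-BuLi (1.0 equiv), THF, −78 °C; then 9 (1.5 equiv), −78 °C to rt; CO2 (gas), −20 °C to rt; cold 1 M HCl to pH 3
Reagents that add atoms: carbon dioxide, O=C=O
Why: sec-BuLi removes the ring proton of 3 that lies between fluorine and a benzyloxy oxygen, the most acidic C–H because both heteroatoms activate it, to give aryllithium 10, which on warming in the presence of 9 expels LiF to form 3,5-bis(benzyloxy)benzyne 11. The alkylmagnesium adds to the aryne carbon that carried fluorine, away from the flanking benzyloxy group, so the new aryl–magnesium bond of 12 sits next to oxygen where induction and Mg–O coordination stabilise it, and CO2 then carboxylates exactly that carbon. The closest known reaction type is the addition of alkyllithium or Grignard reagents to 3-alkoxybenzynes generated from ortho-metalated 3-haloaryl ethers with CO2 quench, the classical entry to 6-alkylsalicylic and 6-alkyl-2,4-dialkoxybenzoic acids. No ring is closed and no stereocentre is formed; the silyloxy-bearing (S) centre of 9 is remote and untouched. Two selectivities are needed: site-selective lithiation (the site between the two ethers is less acidic and cannot eliminate, and benzylic deprotonation is held back by one equivalent of base at −78 °C) and regioselective aryne addition (secured by the ortho benzyloxy group, which polarises the aryne so that the carbanion develops beside it). The excess of 9 should ensure that the aryne is captured by the alkyl nucleophile and not by 10 or 12.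

Step 7
Reactants: 14 5-bromobenzene-1,3-diol
Product: 15 3-(benzyloxy)-5-bromophenol
Conditions: BnBr (1.0 equiv), K2CO3, acetone, reflux
Reagents that add atoms: benzyl bromide, BrCc1ccccc1
Why: Statistical Williamson mono-alkylation of a symmetrical resorcinol with one equivalent of halide should give the monoether, separable by chromatography from the dibenzyl ether and from recyclable diol.

Step 8
Reactants: 15 3-(benzyloxy)-5-bromophenol
Product: 16 [3-(benzyloxy)-5-bromophenoxy]tri(propan-2-yl)silane
Conditions: TIPSCl, imidazole, DMF, rt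
Reagents that add atoms: triisopropylsilyl chloride, CC(C)[Si](Cl)(C(C)C)C(C)C
Why: Imidazole-promoted silylation of the phenol installs a bulky aryl silyl ether that is orthogonal to the benzyl ethers and, being fluoride-labile but acid-resistant, also to the alkyl TBS ether.

Step 9
Reactants: 17 6-bromohex-1-ene; 18 (R)-2-propyloxirane
Product: 20 (R)-undec-10-en-4-ol, via hex-5-enylmagnesium bromide 19 (not isolated)
Conditions: Mg, THF, 25 °C; then CuI (10 mol %), 18, THF, −30 to 0 °C; aq. NH4Cl
Reagents that add atoms: none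
Why: Copper-catalysed Grignard opening of the terminal epoxide at its CH2 carbon leaves the (R) centre of 18 unchanged and places a terminal alkene seven carbons from the carbinol.

Step 10
Reactants: 20 (R)-undec-10-en-4-ol; 16 [3-(benzyloxy)-5-bromophenoxy]tri(propan-2-yl)silane
Product: 22 (R)-11-[3-(benzyloxy)-5-(triisopropylsilyloxy)phenyl]undecan-4-ol, via bis(9-BBN) adduct 21 (not isolated)
Conditions: 9-BBN (2.3 equiv), THF, 0 °C to rt; then 16, PdCl2(dppf) (5 mol %), aq. K3PO4, DMF, 50 °C
Reagents that add atoms: none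
Why: Anti-Markovnikov hydroboration followed by B-alkyl Suzuki–Miyaura coupling (oxidative addition of zerovalent palladium into the aryl bromide, transmetalation of the primary alkylborane) forms the aryl–CH2 bond; the extra equivalent of borane is taken up by the free hydroxyl as a borinate that hydrolyses on work-up, and the bulky aryl silyl ether should tolerate the phosphate base.

Step 11
Reactants: 13 2,4-bis(benzyloxy)-6-[(S)-8-(tert-butyldimethylsilyloxy)undecyl]benzoic acid; 22 (R)-11-[3-(benzyloxy)-5-(triisopropylsilyloxy)phenyl]undecan-4-ol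
Product: 23 (S)-11-[3-(benzyloxy)-5-(triisopropylsilyloxy)phenyl]undecan-4-yl 2,4-bis(benzyloxy)-6-[(S)-8-(tert-butyldimethylsilyloxy)undecyl]benzoate
Conditions: PPh3, DIAD, toluene, 0 °C to rt
Reagents that add atoms: none
Why: In the Mitsunobu esterification the carboxylate displaces the alkoxyphosphonium group by SN2, inverting the carbinol from (R) to the required (S); because the acid acts as nucleophile, the di-ortho substitution that blocks acyl transfer is no obstacle.

Step 12
Reactants: 23 (S)-11-[3-(benzyloxy)-5-(triisopropylsilyloxy)phenyl]undecan-4-yl 2,4-bis(benzyloxy)-6-[(S)-8-(tert-butyldimethylsilyloxy)undecyl]benzoate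
Product: 24 (S)-11-[3-(benzyloxy)-5-(triisopropylsilyloxy)phenyl]undecan-4-yl 2,4-bis(benzyloxy)-6-[(S)-8-hydroxyundecyl]benzoate
Conditions: HCl (ca. 1% in MeOH), CH2Cl2, 0 °C to rt
Reagents that add atoms: none
Why: Acid-catalysed methanolysis cleaves the alkyl TBS ether far faster than the aryl TIPS ether, whose phenolic oxygen is weakly basic and whose silicon is more hindered, while benzyl ethers and the shielded benzoate are inert.

Step 13
Reactants: 24 (S)-11-[3-(benzyloxy)-5-(triisopropylsilyloxy)phenyl]undecan-4-yl 2,4-bis(benzyloxy)-6-[(S)-8-hydroxyundecyl]benzoate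
Product: 25 (S)-11-[3-(benzyloxy)-5-(triisopropylsilyloxy)phenyl]undecan-4-yl 6-[(S)-8-acetoxyundecyl]-2,4-bis(benzyloxy)benzoate
Conditions: Ac2O, pyridine, DMAP (cat.), CH2Cl2, rt
Reagents that add atoms: acetic anhydride, CC(=O)OC(C)=O
Why: DMAP-catalysed acylation of the only free hydroxyl proceeds with retention, since the C–O bond of the stereocentre is not broken.

Step 14
Reactants: 25 (S)-11-[3-(benzyloxy)-5-(triisopropylsilyloxy)phenyl]undecan-4-yl 6-[(S)-8-acetoxyundecyl]-2,4-bis(benzyloxy)benzoate
Product: 26 (S)-11-[3-(benzyloxy)-5-hydroxyphenyl]undecan-4-yl 6-[(S)-8-acetoxyundecyl]-2,4-bis(benzyloxy)benzoate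
Conditions: TBAF, AcOH, THF, 0 °C
Reagents that add atoms: none
Why: Fluoride-mediated desilylation of an aryl silyl ether is fast at 0 °C, and buffering with acetic acid keeps the medium from hydrolysing or migrating the acetate and the benzoate.

Step 15
Reactants: 26 (S)-11-[3-(benzyloxy)-5-hydroxyphenyl]undecan-4-yl 6-[(S)-8-acetoxyundecyl]-2,4-bis(benzyloxy)benzoate
Product: 27 (S)-11-[3-(benzyloxy)-5-(sulfooxy)phenyl]undecan-4-yl 6-[(S)-8-acetoxyundecyl]-2,4-bis(benzyloxy)benzoate
Conditions: SO3·pyridine, pyridine, rt to 40 °C; aq. NaHCO3 work-up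
Reagents that add atoms: sulfur trioxide–pyridine complex, O=S(=O)([O-])[n+]1ccccc1
Why: O-Sulfonation of a phenol with the SO3·pyridine complex is the standard route to aryl sulfate half-esters, and the single free phenol of 26 is the only site able to react.

Step 16
Reactants: 27 (S)-11-[3-(benzyloxy)-5-(sulfooxy)phenyl]undecan-4-yl 6-[(S)-8-acetoxyundecyl]-2,4-bis(benzyloxy)benzoate
Product: 28 integracin D, (S)-11-[3-hydroxy-5-(sulfooxy)phenyl]undecan-4-yl 6-[(S)-8-acetoxyundecyl]-2,4-dihydroxybenzoate
Conditions: H2 (1 atm), 10% Pd/C, MeOH, rt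
Reagents that add atoms: none
Why: Catalytic hydrogenolysis removes the three benzyl ethers under neutral conditions that leave the sulfate salt, the acetate, the benzoate and both stereocentres intact.

**Compound list**

1 | 1-fluoro-3,5-dimethoxybenzene | COc1cc(F)cc(OC)c1 | starting material
2 | 5-fluorobenzene-1,3-diol | Oc1cc(O)cc(F)c1 | intermediate
3 | 1,3-bis(benzyloxy)-5-fluorobenzene | Fc1cc(OCc2ccccc2)cc(OCc2ccccc2)c1 | intermediate
4 | 1-bromo-6-chlorohexane | ClCCCCCCBr | starting material
5 | (S)-2-propyloxirane | CCC[C@H]1CO1 | starting material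
6 | 6-chlorohexylmagnesium bromide | ClCCCCCC[Mg]Br | intermediate
7 | (S)-11-chloroundecan-4-ol | CCC[C@H](O)CCCCCCCCl | intermediate
8 | (S)-tert-butyl[(11-chloroundecan-4-yl)oxy]dimethylsilane | CCC[C@H](O[Si](C)(C)C(C)(C)C)CCCCCCCCl | intermediate
9 | (S)-{8-[(tert-butyldimethylsilyl)oxy]undecyl}magnesium chloride | CCC[C@@H](CCCCCCC[Mg]Cl)O[Si](C)(C)C(C)(C)C | intermediate
10 | [2,4-bis(benzyloxy)-6-fluorophenyl]lithium | [Li]c1c(F)cc(OCc2ccccc2)cc1OCc1ccccc1 | intermediate
11 | 3,5-bis(benzyloxy)benzyne (3,5-bis(benzyloxy)-1,2-didehydrobenzene) | C1#CC(OCc2ccccc2)=CC(OCc2ccccc2)=C1 | intermediate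
12 | {2,4-bis(benzyloxy)-6-[(S)-8-(tert-butyldimethylsilyloxy)undecyl]phenyl}magnesium chloride | CCC[C@@H](CCCCCCCc1cc(OCc2ccccc2)cc(OCc2ccccc2)c1[Mg]Cl)O[Si](C)(C)C(C)(C)C | intermediate
13 | 2,4-bis(benzyloxy)-6-[(S)-8-(tert-butyldimethylsilyloxy)undecyl]benzoic acid | CCC[C@@H](CCCCCCCc1cc(OCc2ccccc2)cc(OCc2ccccc2)c1C(=O)O)O[Si](C)(C)C(C)(C)C | intermediate
14 | 5-bromobenzene-1,3-diol | Oc1cc(O)cc(Br)c1 | starting material
15 | 3-(benzyloxy)-5-bromophenol | Oc1cc(Br)cc(OCc2ccccc2)c1 | intermediate
16 | [3-(benzyloxy)-5-bromophenoxy]tri(propan-2-yl)silane | CC(C)[Si](Oc1cc(Br)cc(OCc2ccccc2)c1)(C(C)C)C(C)C | intermediate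
17 | 6-bromohex-1-ene | C=CCCCCBr | starting material
18 | (R)-2-propyloxirane | CCC[C@@H]1CO1 | starting material
19 | hex-5-enylmagnesium bromide | C=CCCCC[Mg]Br | intermediate
20 | (R)-undec-10-en-4-ol | CCC[C@@H](O)CCCCCC=C | intermediate
21 | 9-{(R)-8-[(9-borabicyclo[3.3.1]nonan-9-yl)oxy]undecyl}-9-borabicyclo[3.3.1]nonane | CCC[C@@H](OB1C2CCCC1CCC2)CCCCCCCB1C2CCCC1CCC2 | intermediate
22 | (R)-11-[3-(benzyloxy)-5-(triisopropylsilyloxy)phenyl]undecan-4-ol | CCC[C@@H](O)CCCCCCCc1cc(OCc2ccccc2)cc(O[Si](C(C)C)(C(C)C)C(C)C)c1 | intermediate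
23 | (S)-11-[3-(benzyloxy)-5-(triisopropylsilyloxy)phenyl]undecan-4-yl 2,4-bis(benzyloxy)-6-[(S)-8-(tert-butyldimethylsilyloxy)undecyl]benzoate | CCC[C@@H](CCCCCCCc1cc(OCc2ccccc2)cc(OCc2ccccc2)c1C(=O)O[C@@H](CCC)CCCCCCCc1cc(OCc2ccccc2)cc(O[Si](C(C)C)(C(C)C)C(C)C)c1)O[Si](C)(C)C(C)(C)C | intermediate
24 | (S)-11-[3-(benzyloxy)-5-(triisopropylsilyloxy)phenyl]undecan-4-yl 2,4-bis(benzyloxy)-6-[(S)-8-hydroxyundecyl]benzoate | CCC[C@@H](CCCCCCCc1cc(OCc2ccccc2)cc(OCc2ccccc2)c1C(=O)O[C@@H](CCC)CCCCCCCc1cc(OCc2ccccc2)cc(O[Si](C(C)C)(C(C)C)C(C)C)c1)O | intermediate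
25 | (S)-11-[3-(benzyloxy)-5-(triisopropylsilyloxy)phenyl]undecan-4-yl 6-[(S)-8-acetoxyundecyl]-2,4-bis(benzyloxy)benzoate | CCC[C@@H](CCCCCCCc1cc(OCc2ccccc2)cc(OCc2ccccc2)c1C(=O)O[C@@H](CCC)CCCCCCCc1cc(OCc2ccccc2)cc(O[Si](C(C)C)(C(C)C)C(C)C)c1)OC(C)=O | intermediate
26 | (S)-11-[3-(benzyloxy)-5-hydroxyphenyl]undecan-4-yl 6-[(S)-8-acetoxyundecyl]-2,4-bis(benzyloxy)benzoate | CCC[C@@H](CCCCCCCc1cc(OCc2ccccc2)cc(OCc2ccccc2)c1C(=O)O[C@@H](CCC)CCCCCCCc1cc(O)cc(OCc2ccccc2)c1)OC(C)=O | intermediate
27 | (S)-11-[3-(benzyloxy)-5-(sulfooxy)phenyl]undecan-4-yl 6-[(S)-8-acetoxyundecyl]-2,4-bis(benzyloxy)benzoate | CCC[C@@H](CCCCCCCc1cc(OCc2ccccc2)cc(OCc2ccccc2)c1C(=O)O[C@@H](CCC)CCCCCCCc1cc(OCc2ccccc2)cc(OS(=O)(=O)O)c1)OC(C)=O | intermediate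
28 | integracin D, (S)-11-[3-hydroxy-5-(sulfooxy)phenyl]undecan-4-yl 6-[(S)-8-acetoxyundecyl]-2,4-dihydroxybenzoate | CCC[C@@H](CCCCCCCc1cc(O)cc(O)c1C(=O)O[C@@H](CCC)CCCCCCCc1cc(O)cc(OS(=O)(=O)O)c1)OC(C)=O | target

**Step count**

Total step count: 16.
Longest linear sequence: 10 steps (steps 3, 4, 5, 6, 11, 12, 13, 14, 15, 16).

**Steps most likely to fail**

Step 6. Three processes could erode it: deprotonation at a benzylic OCH2 position followed by Wittig rearrangement, capture of the aryne by aryllithium in place of the alkyl Grignard reagent, and incomplete carboxylation of the hindered arylmagnesium. The fallback sets out from 14 and 9 and builds the same acid without an aryne. 5-Bromobenzene-1,3-diol 14 would be benzylated twice (BnBr, K2CO3, DMF) to 1,3-bis(benzyloxy)-5-bromobenzene F1. F1 would be coupled with Grignard reagent 9 under PdCl2(dppf) catalysis (Kumada–Corriu coupling) to (S)-{[11-(3,5-bis(benzyloxy)phenyl)undecan-4-yl]oxy}(tert-butyl)dimethylsilane F2. NBS in MeCN at 0 °C should brominate the ring carbon between the chain and one benzyloxy group, para to the other, giving (S)-{[11-(3,5-bis(benzyloxy)-2-bromophenyl)undecan-4-yl]oxy}(tert-butyl)dimethylsilane F3. Bromine–lithium exchange with n-BuLi in THF at −78 °C, which outruns benzylic deprotonation, followed by CO2 would return the route at acid 13.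

Step 11. The encumbered carboxylate may displace slowly, so that elimination of the activated alcohol or acylation of the reduced azodicarboxylate takes over and inversion is incomplete. The fallback sets out from 22 and separates activation from displacement. Alcohol 22 would be converted with MsCl and Et3N in CH2Cl2 at 0 °C into (R)-11-[3-(benzyloxy)-5-(triisopropylsilyloxy)phenyl]undecan-4-yl methanesulfonate F4. The cesium carboxylate of 13 (Cs2CO3, DMF, 50 °C) would then displace the mesylate with inversion and rejoin the route at ester 23.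

Step 15. Sulfonation may stop short, sulfur trioxide may attack the electron-rich resorcinol carbons, and the sulfate half-ester may hydrolyse while an amphiphilic salt is being purified. The fallback sets out from 26 and introduces the sulfate in masked, neutral form. Phenol 26 would react with 2,2,2-trichloroethyl chlorosulfate (Et3N, DMAP, THF) to give (S)-11-{3-(benzyloxy)-5-[(2,2,2-trichloroethoxy)sulfonyloxy]phenyl}undecan-4-yl 6-[(S)-8-acetoxyundecyl]-2,4-bis(benzyloxy)benzoate F5, which can be chromatographed on silica. Reductive fragmentation of the trichloroethyl group with Zn dust and HCO2NH4 in MeOH would release the sulfate half-ester and rejoin the route at 27.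

**Further compounds**

F1 | step 6 | 1,3-bis(benzyloxy)-5-bromobenzene | Brc1cc(OCc2ccccc2)cc(OCc2ccccc2)c1
F2 | step 6 | (S)-{[11-(3,5-bis(benzyloxy)phenyl)undecan-4-yl]oxy}(tert-butyl)dimethylsilane | CCC[C@@H](CCCCCCCc1cc(OCc2ccccc2)cc(OCc2ccccc2)c1)O[Si](C)(C)C(C)(C)C
F3 | step 6 | (S)-{[11-(3,5-bis(benzyloxy)-2-bromophenyl)undecan-4-yl]oxy}(tert-butyl)dimethylsilane | CCC[C@@H](CCCCCCCc1cc(OCc2ccccc2)cc(OCc2ccccc2)c1Br)O[Si](C)(C)C(C)(C)C
F4 | step 11 | (R)-11-[3-(benzyloxy)-5-(triisopropylsilyloxy)phenyl]undecan-4-yl methanesulfonate | CCC[C@@H](OS(C)(=O)=O)CCCCCCCc1cc(OCc2ccccc2)cc(O[Si](C(C)C)(C(C)C)C(C)C)c1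
F5 | step 15 | (S)-11-{3-(benzyloxy)-5-[(2,2,2-trichloroethoxy)sulfonyloxy]phenyl}undecan-4-yl 6-[(S)-8-acetoxyundecyl]-2,4-bis(benzyloxy)benzoate | CCC[C@@H](CCCCCCCc1cc(OCc2ccccc2)cc(OCc2ccccc2)c1C(=O)O[C@@H](CCC)CCCCCCCc1cc(OCc2ccccc2)cc(OS(=O)(=O)OCC(Cl)(Cl)Cl)c1)OC(C)=O
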